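Read the plateau first.

| flask | first end groups | second end groups | remark | time |
|---|---|---|---|---|
| Wednesday's | 1.1 M | 1.1 M | the very flask that is asked about, followed so far |  |
| Tuesday's | 2.2 M | 1.1 M | run made earlier |  |
| flask | 1.1 M | 1.10 M |  | 40 min |

Wednesday's run (percent of the first end groups charged)

| time / min | links / % | first end groups / % |
|---|---|---|
| 2.50 | 15.4 | 0.3 |
| 4.00 | 15.3 | 0 |
| 6.00 | 14.2 | 0 |
| 10.0 | 14.4 | 0.5 |
| 15.0 | 15.3 | 0.2 |
| 20.0 | 15.3 | 0 |
| 30.0 | 14.4 | 0.5 |

Tuesday's run (percent of the first end groups charged)

| time / s | links / % | first end groups / % |
|---|---|---|
| 10.0 | 8.1 | 58.9 |
| 15.0 | 9.2 | 53.8 |
| 20.0 | 7.4 | 52.9 |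
| 30.0 | 7.4 | 50.5 |
| 50.0 | 7.7 | 50.1 |
| 80.0 | 7.3 | 51.2 |
| 120 | 8.1 | 50.3 |

(readings scatter by 0.5 percentage points)

- alpha: at 40 min take out 90 % of the links then present, then wait 40 min
- gamma: at 40 min add first end groups, 50.0 % of the amount charged, then wait 40 min
- eta: change nothing and wait 40 min more

- what is taken out of links is counted as made
- the numbers in the tables scatter by 0.5 percentage points (one standard deviation)
- reactions considered so far: first end groups + second end groups -> links; first end groups + second end groups -> rings; second end groups <-> dormant form
- additions bring no volume worth counting

* links, in percent of the first end groups first charged, at 40 min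
* which option adds most links ("none" when 2 percentage points or less is all one gets) (alpha / gamma / eta / none)
* links present, with what was taken out counted in, in percent of the first end groups first charged, after alpha
* links present, with what was taken out counted in, in percent of the first end groups first charged, after eta

Two chemists, Ines and Tom, stand over Wednesday's flask. Divide the rate at which links form by the rate at which second end groups are used, and time drops out, so a level stretch of readings can be used without any rate constant. Wednesday's link readings average 14.9 %, and with equal charges that reading is the link share, links made per second end group used, the overall selectivity.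

Ines reckons forward. Wednesday's first end groups read 0.3 % at 2.50 min, and links stay level through 30.0 min, so the share gives 14.9 % of the first end groups at 40 min. Tuesday's run, with twice the first end groups, reads a share of 15.8 %. Its first end groups end at 50.3 %, where one-to-one use of 1.1 M leaves 50.0 %, and the scatter is 0.5 percentage points. So she sees no partner left for anything added.

Tom holds that a stock hides. Neither table has a column for the dormant form, and Tuesday's last reading at 120 s comes far earlier than 40 min. If second end groups return from the dormant form, gamma's added first end groups earn the share of 50.0 %, which is 7.4 points, more than the 2 points mark.

The forecast sides with Ines: links at 15 % at 40 min, between 14.4 % and 15.6 %, best option none, with the words “Added first end groups therefore find no partner”.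

The flask gives 14.8 % at 40.0 min, and the best option is none.

    first end groups + second end groups → links (k = 0.0311 M⁻¹ s⁻¹)
    first end groups + second end groups → rings, rate k2*[first end groups] as long as [second end groups] is above zero (k = 0.0480 s⁻¹)
    second end groups ⇌ dormant form (K = 1.30, k = 0.164 s⁻¹)

Gamma adds 0 points, with [dormant form] at 1.41 × 10⁻⁶ M at 40.0 min. Ines's share reckoning stands 0.097 points from that result. Tom's stock appears in a neighbour flask charged with 0.66 M of first end groups against 1.10 M of second end groups. There, at 40.0 min, links reach 20.5 % of the first end groups charged, more than the link share of 14.9 % read on Wednesday's run, with 17 % of the charged second end groups free and [dormant form] at 0.249 M.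

The data stem from a simulated flask with constants of no real substance; noise was put on by code.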